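Late in both earlier runs Sub levels off: its last reading is 20.7% in Tuesday's run and 21.4% in Friday's, although the Sub charges differ by a factor of 3.00.

| flask | Sub | Ptn | Bse | Spx | remark | time |
|---|---|---|---|---|---|---|
| Tuesday's | 0.0030 M | 0.80 equiv | 0.50 equiv | 2 mM | run made earlier |  |
| Friday's | 0.0010 M | 0.80 equiv | 0.50 equiv | 2 mM | run made earlier |  |
| cedar | 0.0020 M | 0.800 equiv | 0.500 equiv | 2.00 mM |  | 2.0 h |
| larch | 0.0020 M | 0.800 equiv | 0.650 equiv | 2.00 mM |  | 2.0 h |

| run | time / min | Sub / % | Tgt / % |
|---|---|---|---|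
| Tuesday's | 2.00 | 33.4 | 66.8 |
| Tuesday's | 3.00 | 30.4 | 71.0 |
| Tuesday's | 4.00 | 27.8 | 72.9 |
| Tuesday's | 6.00 | 24.9 | 74.7 |
| Tuesday's | 10.0 | 22.8 | 77.6 |
| Tuesday's | 15.0 | 21.3 | 78.5 |
| Tuesday's | 25.0 | 20.7 | 79.5 |
| Friday's | 1.33 | 52.4 | 48.1 |
| Friday's | 4.00 | 34.6 | 65.9 |
| Friday's | 6.00 | 30.1 | 70.0 |
| Friday's | 10.0 | 25.9 | 75.2 |
| Friday's | 15.0 | 22.8 | 76.7 |
| Friday's | 20.0 | 22.4 | 78.0 |
| Friday's | 25.0 | 21.4 | 78.4 |

(standard deviation of a reading: 0.5 percentage points)

- the earlier runs were read with a standard deviation of 0.5 percentage points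

* part of the Sub that has reacted at the end, cedar
* part of the Sub that has reacted at the end, larch
* what raising the equivalents of Bse from its lowest to its highest value here does to the part of the Sub that has reacted (changes below 5 percentage points count as none) (no change / it rises / it falls)

What stops Sub? At the last Tuesday reading, Sub and Tgt sum to 100%, so no visible loss competes. A plateau indifferent to concentration suggests a charge running out, and Ptn stands at 0.80 equiv. I call 80.0% the ceiling, the part of the Sub that a one-to-one use of the Ptn charge, the limiting reagent, can convert.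

But Tuesday's run reaches 79.3%, short of the ceiling. Is that another plateau? Take Friday's run, the more dilute. Its gap to the ceiling falls from 10 points at 6.00 min to 2.8 points at 15.0 min. Dividing the mean gap by the mean closing speed gives a time constant of 7.95 min. The exact exponential gives 7.07 min, so the mean's error is harmless. Cedar's 0.0020 M lies between the two earlier charges, and its 2.0 h is 15.1 such constants, so I expect it to reach the ceiling.

And larch, at 0.650 equiv of Bse? The ceiling contains no Bse, so my reckoning gives 80.0% there too, though that charge is untested.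

The forecast also says 80% for cedar, 80% for larch and no change; the unchanged plateau, it says, “argues against an equilibrium”.

The flasks give 80.0% for cedar and 80.0% for larch, no change, with a change of 0 points.

    Sub + Ptn → Byp + Tgt (k = 25.0 /M/s)
    Spx + Bse → Spx.Bse (k = 1.60 /M/s)
    Byp + Bse ⇌ Byp.Bse (K = 3.10 × 10⁷ /M, k = 130 /M/s)
    Ptn + Byp ⇌ Ptn.Byp, settled at all times (K = 7200 /M)

Both results sit on the ceiling of 80.0%, and neither the Spx loss nor the joining to Ptn.Byp moves cedar's answer. A neighbour of cedar with 0.200 equiv of Ptn has a ceiling of 20.0% and gives 20.0%. Cedar has come to rest for what is asked: free Ptn stands at 0% of its charge after 1.00 h, and at ten times the time, after 20.0 h, the reacted part in cedar is 80.0%; larch after 20.0 h gives 80.0%. Other species still shift slightly in cedar: between 2.00 h and 20.0 h, Byp goes from 7.53 × 10⁻⁴ M to 7.60 × 10⁻⁴ M, and Spx.Bse from 1.53 × 10⁻⁴ M to 1.60 × 10⁻⁴ M.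

(The runs stem from a simulated flask from invented constants, noise included.)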